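**Retrosynthetic overview**

1. Target acid 17 ⇐ methyl ester 16 by saponification.
2. 16 ⇐ racemic Baylis–Hillman carbonate 13 + formaldehyde in one flask: O1–C2 by stereoconvergent palladium-catalysed allylic etherification with the formaldehyde hemiacetal alkoxide, then C6–C5 by acetal-initiated vinylsilane cyclisation. The only ring, the 3,6-dihydro-2H-pyran, is closed here.
3. Enabling feature: ring atom O1 sits between C6H2 (a formaldehyde-level carbon, allylic to the ring C4=C5 double bond) and C2, the allylic carbinol carbon of the 2-methylene ester unit C2–C(=CH2)–CO2R. C2 can therefore come from a π-allyl electrophile, and C6–C5 from an O1=C6H2 oxocarbenium ion and a C5-silylated alkene.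
4. 13 ⇐ β,γ-unsaturated aldehyde 9 + methyl propiolate (vinylalumination), then Boc2O; 9 ⇐ (Z)-vinylsilane 8, made by tethered trans-hydrosilylation of homopropargylic alcohol 5.
5. 5 ⇐ terminal alkyne 3 + ethylene oxide; 3 ⇐ (5E,9E)-farnesylacetone 1, which supplies C5 and the whole triene side chain.

Key step: step 8

Assumption: 1 is used as the commercial all-E isomer, and the (R,R)-enantiomer of the ligand is taken to deliver (R) at C2; should the sense be the opposite, the (S,S)-ligand is used.

**Step 1**
Reactants: 1 (5E,9E)-6,10,14-trimethylpentadeca-5,9,13-trien-2-one (farnesylacetone)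
Product: 3 (5E,9E)-6,10,14-trimethylpentadeca-5,9,13-trien-1-yne, via enol phosphate 2 (not isolated)
Conditions: LDA, THF, −78 °C; ClP(O)(OEt)2, −78 °C → rt; LDA (2.3 equiv), −78 °C → rt; H2O
Reagents that add atoms: none
Why: Kinetic deprotonation at the methyl group, O-phosphorylation and base-induced elimination of diethyl phosphate from 2 (methyl ketone to terminal alkyne through an enol phosphate) should give the 1-alkyne without touching the trisubstituted alkenes.

**Step 2**
Reactants: 3 (5E,9E)-6,10,14-trimethylpentadeca-5,9,13-trien-1-yne; 4 ethylene oxide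
Product: 5 (7E,11E)-8,12,16-trimethylheptadeca-7,11,15-trien-3-yn-1-ol
Conditions: n-BuLi, THF–DMPU, −78 → −20 °C; ethylene oxide, −20 °C → rt; H2O
Reagents that add atoms: none
Why: Ring opening of ethylene oxide by the lithium acetylide (acetylide alkylation of an epoxide) should give the homopropargylic alcohol whose hydroxyl group anchors the silicon tether of the next step.

**Step 3**
Reactants: 5 (7E,11E)-8,12,16-trimethylheptadeca-7,11,15-trien-3-yn-1-ol
Product: 7 2,2-dimethyl-3-[(3E,7E)-4,8,12-trimethyltrideca-3,7,11-trien-1-yl]-5,6-dihydro-2H-1,2-oxasiline, via dimethylsilyl ether 6 (not isolated)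
Conditions: (HMe2Si)2NH, neat, rt, then evaporation; [Cp*Ru(MeCN)3]PF6 (2 mol %), CH2Cl2, 0 °C → rt
Reagents that add atoms: 1,1,3,3-tetramethyldisilazane, C[SiH](C)N[SiH](C)C
Why: Silylation to 6 and cationic ruthenium-catalysed intramolecular trans-hydrosilylation in the 6-endo-dig mode (tethered alkyne hydrosilylation) should place silicon on the alkyne carbon distal to oxygen and, through the ring, cis to the CH2CH2O arm, which fixes the (Z)-vinylsilane geometry.

**Step 4**
Reactants: 7 2,2-dimethyl-3-[(3E,7E)-4,8,12-trimethyltrideca-3,7,11-trien-1-yl]-5,6-dihydro-2H-1,2-oxasiline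
Product: 8 (3Z,7E,11E)-8,12,16-trimethyl-4-(trimethylsilyl)heptadeca-3,7,11,15-tetraen-1-ol
Conditions: MeLi (3 equiv), THF, −78 → 0 °C; H2O
Reagents that add atoms: methyllithium, [Li]C
Why: Nucleophilic cleavage of the Si–O bond by methyllithium (ring opening of a cyclic siloxane) should free the primary alcohol and leave a (Z)-alkenyltrimethylsilane with unchanged alkene geometry.

**Step 5**
Reactants: 8 (3Z,7E,11E)-8,12,16-trimethyl-4-(trimethylsilyl)heptadeca-3,7,11,15-tetraen-1-ol
Product: 9 (3Z,7E,11E)-8,12,16-trimethyl-4-(trimethylsilyl)heptadeca-3,7,11,15-tetraenal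
Conditions: DMP [1,1,1-triacetoxy-1λ5,2-benziodoxol-3(1H)-one], pyridine, CH2Cl2, 0 °C; used at once
Reagents that add atoms: none
Why: Buffered, non-basic oxidation with the hypervalent iodine reagent (Dess–Martin oxidation) should give the β,γ-unsaturated aldehyde without migration of the double bond into conjugation.

**Step 6**
Reactants: 9 (3Z,7E,11E)-8,12,16-trimethyl-4-(trimethylsilyl)heptadeca-3,7,11,15-tetraenal; 10 methyl propiolate
Product: 12 methyl (5Z,9E,13E)-3-hydroxy-10,14,18-trimethyl-2-methylidene-6-(trimethylsilyl)nonadeca-5,9,13,17-tetraenoate (racemic), via vinylalane 11 (not isolated)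
Conditions: i-Bu2AlH, NMO, THF, 0 °C; methyl propiolate, 0 °C; then 9, 0 °C → rt; aq Rochelle salt
Reagents that add atoms: none
Why: 1,4-Hydroalumination of methyl propiolate gives the α-aluminated acrylate 11, which adds to the aldehyde under non-basic conditions (vinylalumination route to Morita–Baylis–Hillman adducts); the carbinol centre forms without control because the key step sets it anew.

**Step 7**
Reactants: 12 methyl (5Z,9E,13E)-3-hydroxy-10,14,18-trimethyl-2-methylidene-6-(trimethylsilyl)nonadeca-5,9,13,17-tetraenoate (racemic)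
Product: 13 methyl (5Z,9E,13E)-3-[(tert-butoxycarbonyl)oxy]-10,14,18-trimethyl-2-methylidene-6-(trimethylsilyl)nonadeca-5,9,13,17-tetraenoate (racemic)
Conditions: Boc2O, DMAP (10 mol %), CH2Cl2, 0 °C → rt
Reagents that add atoms: di-tert-butyl dicarbonate, CC(C)(C)OC(=O)OC(=O)OC(C)(C)C
Why: DMAP-catalysed O-acylation of the secondary allylic alcohol (carbonate formation) installs the ionisable leaving group whose tert-butoxide later captures formaldehyde.

**Step 8**
Reactants: 13 methyl (5Z,9E,13E)-3-[(tert-butoxycarbonyl)oxy]-10,14,18-trimethyl-2-methylidene-6-(trimethylsilyl)nonadeca-5,9,13,17-tetraenoate (racemic); 14 formaldehyde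
Product: 16 methyl 2-[(2R)-5-[(3E,7E)-4,8,12-trimethyltrideca-3,7,11-trien-1-yl]-3,6-dihydro-2H-pyran-2-yl]prop-2-enoate, via tert-butoxymethyl ether 15 (not isolated)
Conditions: Pd2(dba)3·CHCl3 (2.5 mol %), (R,R)-DACH-phenyl ligand [N,N′-(1R,2R)-cyclohexane-1,2-diylbis(2-diphenylphosphanylbenzamide), 7.5 mol %], monomeric CH2O (3 equiv, from cracked paraformaldehyde), CH2Cl2, 0 °C → rt; volatiles and excess CH2O removed in vacuo in the same flask; then CH2Cl2, 2,6-di-tert-butyl-4-methylpyridine, Me3SiOTf (1.2 equiv), −78 → −40 °C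
Reagents that add atoms: none
Why: Proposed new method: zerovalent palladium ionises racemic 13 with loss of CO2 to a π-allylpalladium cation whose two faces interconvert faster than capture, while the released tert-butoxide adds to formaldehyde and the hemiformal alkoxide attacks the substituted allyl terminus C2 inside the chiral ligand pocket, which makes O1–C2 and sets the one stereocentre (R) by ligand control for both enantiomers of 13 (dynamic kinetic asymmetric allylic etherification) to give 15. Me3SiOTf then ionises the mixed formaldehyde acetal reversibly to the O1=C6H2 oxocarbenium ion, whose only irreversible exit is attack by the (Z)-vinylsilane at its silicon-bearing carbon C5 and loss of Me3Si+ from the β-silyl cation at C4, so that C6–C5 and the C4=C5 double bond arise together. The closest known reaction types are the palladium-catalysed dynamic kinetic asymmetric etherification of Baylis–Hillman carbonates with primary alcohols, the capture of π-allylpalladium intermediates by hemiacetal alkoxides formed from formaldehyde, and the acetal-initiated cyclisation of (Z)-vinylsilanes to 3,6-dihydro-2H-pyrans; new are the formaldehyde hemiacetal alkoxide as external nucleophile on this allyl system and the telescoping of both events. The ring closes in the 6-endo mode with respect to the vinylsilane (ipso attack, both alkene carbons end in the ring), the 5-exo alternative being disfavoured because it would place the cation α to silicon. The step needs branched regioselectivity at the allyl unit (secured by the ligand, as with other alcohols on this substrate class), ionisation of the acetal towards O1 (secured by reversibility and the intramolecular trap) and retention at C2 (no bond to C2 is broken after it forms).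

**Step 9**
Reactants: 16 methyl 2-[(2R)-5-[(3E,7E)-4,8,12-trimethyltrideca-3,7,11-trien-1-yl]-3,6-dihydro-2H-pyran-2-yl]prop-2-enoate
Product: 17 2-[(2R)-5-[(3E,7E)-4,8,12-trimethyltrideca-3,7,11-trien-1-yl]-3,6-dihydro-2H-pyran-2-yl]prop-2-enoic acid
Conditions: LiOH·H2O, THF–H2O (3:1), 0 °C → rt; then 1 M HCl to pH 3, 0 °C
Reagents that add atoms: lithium hydroxide, [Li+].[OH-]
Why: Saponification of the methyl ester (ester hydrolysis) should give the acid, and C2 carries no hydrogen α to a carbonyl group, so its configuration is not at risk under these mild conditions.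

**Compound list**

1 | (5E,9E)-6,10,14-trimethylpentadeca-5,9,13-trien-2-one | CC(=O)CC/C=C(\C)CC/C=C(\C)CCC=C(C)C | starting material
2 | diethyl (5E,9E)-6,10,14-trimethylpentadeca-1,5,9,13-tetraen-2-yl phosphate | C=C(OP(=O)(OCC)OCC)CC/C=C(\C)CC/C=C(\C)CCC=C(C)C | intermediate
3 | (5E,9E)-6,10,14-trimethylpentadeca-5,9,13-trien-1-yne | C#CCC/C=C(\C)CC/C=C(\C)CCC=C(C)C | intermediate
4 | ethylene oxide | C1CO1 | starting material
5 | (7E,11E)-8,12,16-trimethylheptadeca-7,11,15-trien-3-yn-1-ol | OCCC#CCC/C=C(\C)CC/C=C(\C)CCC=C(C)C | intermediate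
6 | dimethyl{[(7E,11E)-8,12,16-trimethylheptadeca-7,11,15-trien-3-yn-1-yl]oxy}silane | C[SiH](C)OCCC#CCC/C=C(\C)CC/C=C(\C)CCC=C(C)C | intermediate
7 | 2,2-dimethyl-3-[(3E,7E)-4,8,12-trimethyltrideca-3,7,11-trien-1-yl]-5,6-dihydro-2H-1,2-oxasiline | C[Si]1(C)OCCC=C1CC/C=C(\C)CC/C=C(\C)CCC=C(C)C | intermediate
8 | (3Z,7E,11E)-8,12,16-trimethyl-4-(trimethylsilyl)heptadeca-3,7,11,15-tetraen-1-ol | OCC/C=C(\[Si](C)(C)C)CC/C=C(\C)CC/C=C(\C)CCC=C(C)C | intermediate
9 | (3Z,7E,11E)-8,12,16-trimethyl-4-(trimethylsilyl)heptadeca-3,7,11,15-tetraenal | O=CC/C=C(\[Si](C)(C)C)CC/C=C(\C)CC/C=C(\C)CCC=C(C)C | intermediate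
10 | methyl propiolate | C#CC(=O)OC | starting material
11 | [1-(methoxycarbonyl)ethenyl]bis(2-methylpropyl)alane | C=C(C(=O)OC)[Al](CC(C)C)CC(C)C | intermediate
12 | methyl (5Z,9E,13E)-3-hydroxy-10,14,18-trimethyl-2-methylidene-6-(trimethylsilyl)nonadeca-5,9,13,17-tetraenoate (racemic) | C=C(C(=O)OC)C(O)C/C=C(\[Si](C)(C)C)CC/C=C(\C)CC/C=C(\C)CCC=C(C)C | intermediate
13 | methyl (5Z,9E,13E)-3-[(tert-butoxycarbonyl)oxy]-10,14,18-trimethyl-2-methylidene-6-(trimethylsilyl)nonadeca-5,9,13,17-tetraenoate (racemic) | C=C(C(=O)OC)C(OC(=O)OC(C)(C)C)C/C=C(\[Si](C)(C)C)CC/C=C(\C)CC/C=C(\C)CCC=C(C)C | intermediate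
14 | formaldehyde | C=O | starting material
15 | methyl (3R,5Z,9E,13E)-3-(tert-butoxymethoxy)-10,14,18-trimethyl-2-methylidene-6-(trimethylsilyl)nonadeca-5,9,13,17-tetraenoate | C=C(C(=O)OC)[C@H](OCOC(C)(C)C)C/C=C(\[Si](C)(C)C)CC/C=C(\C)CC/C=C(\C)CCC=C(C)C | intermediate
16 | methyl 2-[(2R)-5-[(3E,7E)-4,8,12-trimethyltrideca-3,7,11-trien-1-yl]-3,6-dihydro-2H-pyran-2-yl]prop-2-enoate | C=C(C(=O)OC)[C@H]1CC=C(CC/C=C(\C)CC/C=C(\C)CCC=C(C)C)CO1 | intermediate
17 | 2-[(2R)-5-[(3E,7E)-4,8,12-trimethyltrideca-3,7,11-trien-1-yl]-3,6-dihydro-2H-pyran-2-yl]prop-2-enoic acid | C=C(C(=O)O)[C@H]1CC=C(CC/C=C(\C)CC/C=C(\C)CCC=C(C)C)CO1 | target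

**Totals**

Total step count: 9. Longest linear sequence: 9 steps (1 → 17).

**Steps most likely to fail**

Step 8 (proposed new method). The π-allyl intermediate may be captured by tert-butoxide or by oligomeric hemiformals instead of the monomeric hemiformal alkoxide. Facial selectivity may erode with so small a nucleophile. The mixed acetal may ionise in the unproductive direction, or the vinylsilane may be hydroxymethylated intermolecularly by residual formaldehyde. The fallback uses known chemistry only and sets out from 13. Palladium-catalysed dynamic kinetic asymmetric etherification with 4-methoxybenzyl alcohol (Pd2(dba)3·CHCl3, same ligand, CH2Cl2) should give the (R)-4-methoxybenzyl ether F1. DDQ in CH2Cl2/pH 7 buffer should free the (R)-configured Baylis–Hillman alcohol F2. MEMCl and i-Pr2NEt should give the (2-methoxyethoxy)methyl ether F3. SnCl4 in CH2Cl2 at −20 °C (acetal-initiated cyclisation of the (Z)-vinylsilane) should close the ring and return to 16.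

Step 6. The β,γ-double bond of 9 may migrate into conjugation, or 9 may enolise on contact with the aluminium reagent before the C–C bond forms. The fallback sets out from 9 and replaces the in situ vinylalane by a preformed ester enolate at low temperature. The lithium enolate of methyl 3-(dimethylamino)propanoate (LDA, THF, −78 °C) should add to 9 to give the β-hydroxy Mannich base F4. N-methylation with MeI and elimination with DBU should then reveal the methylidene group and return to 12.

Step 3. Regiocontrol may be lost through exo-dig closure, or the tethered Si–H may add intermolecularly and oligomerise. The fallback sets out from 5 and drops the tether. Hydroxyl-directed intermolecular trans-hydrosilylation with (EtO)3SiH and [Cp*Ru(MeCN)3]PF6 should place silicon mainly on the distal alkyne carbon and give the (Z)-alkenyltriethoxysilane F5. Excess MeLi in THF should exchange the three ethoxy groups for methyl and return to 8.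

**Further compounds**

F1 | step 8 | methyl (3R,5Z,9E,13E)-3-[(4-methoxyphenyl)methoxy]-10,14,18-trimethyl-2-methylidene-6-(trimethylsilyl)nonadeca-5,9,13,17-tetraenoate | C=C(C(=O)OC)[C@H](OCc1ccc(OC)cc1)C/C=C(\[Si](C)(C)C)CC/C=C(\C)CC/C=C(\C)CCC=C(C)C
F2 | step 8 | methyl (3R,5Z,9E,13E)-3-hydroxy-10,14,18-trimethyl-2-methylidene-6-(trimethylsilyl)nonadeca-5,9,13,17-tetraenoate | C=C(C(=O)OC)[C@H](O)C/C=C(\[Si](C)(C)C)CC/C=C(\C)CC/C=C(\C)CCC=C(C)C
F3 | step 8 | methyl (3R,5Z,9E,13E)-3-[(2-methoxyethoxy)methoxy]-10,14,18-trimethyl-2-methylidene-6-(trimethylsilyl)nonadeca-5,9,13,17-tetraenoate | C=C(C(=O)OC)[C@H](OCOCCOC)C/C=C(\[Si](C)(C)C)CC/C=C(\C)CC/C=C(\C)CCC=C(C)C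
F4 | step 6 | methyl (5Z,9E,13E)-2-[(dimethylamino)methyl]-3-hydroxy-10,14,18-trimethyl-6-(trimethylsilyl)nonadeca-5,9,13,17-tetraenoate (mixture of diastereomers) | CN(C)CC(C(=O)OC)C(O)C/C=C(\[Si](C)(C)C)CC/C=C(\C)CC/C=C(\C)CCC=C(C)C
F5 | step 3 | (3Z,7E,11E)-4-(triethoxysilyl)-8,12,16-trimethylheptadeca-3,7,11,15-tetraen-1-ol | OCC/C=C(\[Si](OCC)(OCC)OCC)CC/C=C(\C)CC/C=C(\C)CCC=C(C)C
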